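**Plan**

- Retrosynthetic cuts: the silyl and methoxymethyl ethers; then C5'–C(acetyl), by cross-coupling at a C5' iodide; then ring B at C6'–C1' and C2'–C3', giving a 3-siloxycyclobutenone and a siloxyalkyne. Further back: C4'–C5' (ketene + a second siloxyalkyne), C3'–CH2 of the prenyl group, and ring A at C4–C5 and O1–C2.
- Enabling feature: ring B is a fully substituted benzene with oxygen on C2', C4' and C6' in a 1,3,5 pattern. O6' is a cyclobutenone carbonyl, O4' its 3-siloxy group, and O2' the oxygen of an ynol ether whose other alkyne carbon (C1') already carries C7 and ring A.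
- Forward order: ring A is made first from a silyl enol ether and propargylmalonyl dichloride, and its alkyne terminus is oxidised to the siloxyalkyne. Separately, a prenyl siloxyalkyne and ketene give the four-membered ring. Ring B then forms in one thermal operation, followed by acetylation at C5' and deprotection.
- Stereochemistry: the target has no stereocentre and no stereogenic double bond, so nothing has to be controlled.

Key step: step 10

Remark: ring A (the pyranone) is numbered O1, C2–C6, the bridging methylene is C7, and ring B is C1'–C6' with C1' on C7, C3' prenylated and C5' acetylated; ketene is taken as a gas made on demand by pyrolysis of acetone.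

**Route**

Step 1
Reactants: 1 diethyl 2-(prop-2-ynyl)malonate
Product: 2 2-(prop-2-ynyl)malonic acid
Conditions: KOH, EtOH/H2O, rt; then cold aqueous HCl to pH 1, extraction
Reagents that add atoms: potassium hydroxide, [K+].[OH-]
Why: Ester saponification at room temperature should give the diacid, which is isolated cold so that the malonic acid does not decarboxylate.

Step 2
Reactants: 2 2-(prop-2-ynyl)malonic acid
Product: 3 2-(prop-2-ynyl)malonyl dichloride
Conditions: SOCl2 (neat), 50 °C; distillation under reduced pressure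
Reagents that add atoms: thionyl chloride, O=S(Cl)Cl
Why: Conversion of a carboxylic acid into its acyl chloride with thionyl chloride is the standard access to substituted malonyl dichlorides, and the terminal alkyne is inert to it.

Step 3
Reactants: 4 pentan-3-one
Product: 5 trimethyl(pent-2-en-3-yloxy)silane (E/Z mixture)
Conditions: Me3SiOTf, Et3N, CH2Cl2, 0 °C
Reagents that add atoms: trimethylsilyl triflate, C[Si](C)(C)OS(=O)(=O)C(F)(F)F
Why: Silyl enol ether formation by soft enolisation of a symmetrical ketone poses no regiochemical question, and the alkene geometry is erased in step 4.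

Step 4
Reactants: 3 2-(prop-2-ynyl)malonyl dichloride; 5 trimethyl(pent-2-en-3-yloxy)silane
Product: 6 6-ethyl-4-hydroxy-5-methyl-3-(prop-2-ynyl)pyran-2-one
Conditions: Et2O, −60 °C → rt; extraction into aqueous NaHCO3, acidification
Reagents that add atoms: none
Why: C-Acylation of the silyl enol ether by one acyl chloride and lactonisation of the enolised 3,5-dioxo acyl chloride (acylative 4-hydroxy-2-pyranone synthesis) should close ring A, with the malonyl carbon and its propargyl group at C3 and the ketone carbons at C5 and C6.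

Step 5
Reactants: 6 6-ethyl-4-hydroxy-5-methyl-3-(prop-2-ynyl)pyran-2-one
Product: 7 6-ethyl-4-(methoxymethoxy)-5-methyl-3-(prop-2-ynyl)pyran-2-one
Conditions: MeOCH2Cl, i-Pr2NEt, CH2Cl2, 0 °C → rt
Reagents that add atoms: chloromethyl methyl ether, COCCl
Why: O-Alkylation of the vinylogous acid at the 4-oxygen (acetal protection) keeps the 2-pyranone and removes the acidic proton that a siloxyalkyne would not tolerate.

Step 6
Reactants: 7 6-ethyl-4-(methoxymethoxy)-5-methyl-3-(prop-2-ynyl)pyran-2-one
Product: 10 6-ethyl-4-(methoxymethoxy)-5-methyl-3-[3-(triisopropylsilyloxy)prop-2-ynyl]pyran-2-one, via lithium acetylide 8 (not isolated), via lithium ynolate 9 (not isolated)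
Conditions: LiN(SiMe3)2 (1.0 equiv), THF, −78 °C; t-BuOOLi (from t-BuOOH + LiN(SiMe3)2, THF, −78 °C), −78 → −10 °C; i-Pr3SiOTf, −78 → 0 °C; Et3N-deactivated silica
Reagents that add atoms: tert-butyl hydroperoxide, CC(C)(C)OO; triisopropylsilyl triflate, CC(C)[Si](C(C)C)(C(C)C)OS(=O)(=O)C(F)(F)F
Why: Oxidation of a lithium acetylide by lithium tert-butyl peroxide (electrophilic oxygen transfer) gives the ynolate, which the bulky silyl triflate traps on oxygen; the hindered amide should remove the acetylenic hydrogen kinetically at −78 °C before the alkyl groups of ring A.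

Step 7
Reactants: 11 1-bromo-3-methylbut-2-ene (prenyl bromide); 12 ethynylmagnesium bromide
Product: 13 5-methylhex-4-en-1-yne
Conditions: HC≡CMgBr (1.5 equiv, THF), CuBr·SMe2 (5 mol%), slow addition of 11, 0 °C → rt; fractional distillation
Reagents that add atoms: none
Why: Copper-catalysed coupling of an alkynyl Grignard reagent with a primary allylic bromide should form the skipped enyne at the unsubstituted allylic terminus, the excess of 12 suppressing a second alkylation.

Step 8
Reactants: 13 5-methylhex-4-en-1-yne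
Product: 16 triisopropyl[(5-methylhex-4-en-1-ynyl)oxy]silane, via lithium acetylide 14 (not isolated), via lithium ynolate 15 (not isolated)
Conditions: LiN(SiMe3)2, THF, −78 °C; t-BuOOLi (from t-BuOOH + LiN(SiMe3)2), −78 → −10 °C; i-Pr3SiOTf, −78 → 0 °C
Reagents that add atoms: tert-butyl hydroperoxide, CC(C)(C)OO; triisopropylsilyl triflate, CC(C)[Si](C(C)C)(C(C)C)OS(=O)(=O)C(F)(F)F
Why: The same acetylide oxidation to a lithium ynolate and O-silylation is applied to a simple alkyl alkyne, the substrate type for which it is routine.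

Step 9
Reactants: 16 triisopropyl[(5-methylhex-4-en-1-ynyl)oxy]silane; 17 acetone
Product: 19 2-(3-methylbut-2-enyl)-3-(triisopropylsilyloxy)cyclobut-2-en-1-one, via ketene 18 (not isolated)
Conditions: ketene stream from hot-wire pyrolysis of acetone passed into 16 in CH2Cl2, 0 °C → rt; short Et3N-deactivated silica plug
Reagents that add atoms: none
Why: Thermal [2+2] cycloaddition of ketene with an electron-rich ynol ether should give the 3-siloxycyclobutenone, since the alkyne carbon remote from oxygen attacks the ketene carbonyl carbon and so places the prenyl group at C2 and the siloxy group at C3.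

Step 10
Reactants: 19 2-(3-methylbut-2-enyl)-3-(triisopropylsilyloxy)cyclobut-2-en-1-one; 10 6-ethyl-4-(methoxymethoxy)-5-methyl-3-[3-(triisopropylsilyloxy)prop-2-ynyl]pyran-2-one
Product: 24 6-ethyl-3-{[6-hydroxy-3-(3-methylbut-2-enyl)-2,4-bis(triisopropylsilyloxy)phenyl]methyl}-4-(methoxymethoxy)-5-methylpyran-2-one, via vinylketene 20 (not isolated), via vinylcyclobutenone 21 (not isolated), via dienylketene 22 (not isolated), via cyclohexadienone 23 (not isolated)
Conditions: 19 (1.5 equiv), 10 (1.0 equiv), toluene (0.3 M), argon, sealed tube, 80 °C then 110 °C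
Reagents that add atoms: none
Why: Danheiser benzannulation: 4π electrocyclic opening of 19 gives (siloxyvinyl)ketene 20, whose carbonyl carbon (C6') is attacked by the alkyne carbon of 10 that carries C7 (C1') while the ketene alpha carbon (C3') bonds to the oxygen-bearing alkyne carbon (C2'). The [2+2] adduct 21 reopens by 4π cleavage of C6'–C3' to dienylketene 22, and ring B closes by thermal 6π electrocyclisation between the ketene carbon and the methylene terminus (C6'–C5'), after which dienone 23 tautomerises to the phenol. The closest known reaction is the same benzannulation of 3-alkylcyclobutenones with triisopropylsiloxyalkynes to resorcinol monosilyl ethers; here the 3-siloxy group supplies the third ring oxygen. No stereocentre is formed. The step needs the [2+2] regiochemistry, which the polarisation of the ynol ether (nucleophilic at the carbon remote from oxygen) dictates, and chemoselectivity for the ketene over the prenyl alkene and ring A, which the neutral conditions and the electron-rich, fully substituted pyranone should secure. Each of the six substituents of ring B is thereby fixed by the partner that carries it.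

Step 11
Reactants: 24 6-ethyl-3-{[6-hydroxy-3-(3-methylbut-2-enyl)-2,4-bis(triisopropylsilyloxy)phenyl]methyl}-4-(methoxymethoxy)-5-methylpyran-2-one
Product: 25 6-ethyl-3-{[6-hydroxy-5-iodo-3-(3-methylbut-2-enyl)-2,4-bis(triisopropylsilyloxy)phenyl]methyl}-4-(methoxymethoxy)-5-methylpyran-2-one
Conditions: N-iodosuccinimide (1.05 equiv), CH2Cl2, −20 → 0 °C, dark
Reagents that add atoms: N-iodosuccinimide, O=C1CCC(=O)N1I
Why: Electrophilic aromatic iodination of a phenol at C5', the only unsubstituted ring carbon and ortho to the free hydroxyl, should outpace iodonium formation at the prenyl alkene, which has no free ortho-hydroxyl to trap it.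

Step 12
Reactants: 25 6-ethyl-3-{[6-hydroxy-5-iodo-3-(3-methylbut-2-enyl)-2,4-bis(triisopropylsilyloxy)phenyl]methyl}-4-(methoxymethoxy)-5-methylpyran-2-one; 26 tributyl(1-ethoxyvinyl)stannane
Product: 28 3-{[5-acetyl-6-hydroxy-3-(3-methylbut-2-enyl)-2,4-bis(triisopropylsilyloxy)phenyl]methyl}-6-ethyl-4-hydroxy-5-methylpyran-2-one, via enol ether 27 (not isolated)
Conditions: Pd(PPh3)4 (10 mol%), CuI (20 mol%), DMF, 70 °C; then 2 M HCl, THF, rt
Reagents that add atoms: water, O
Why: Stille coupling of the aryl iodide with an alpha-alkoxyvinylstannane as acetyl anion equivalent, with CuI to speed transmetalation at the doubly ortho-substituted carbon, followed by acid hydrolysis of the enol ether to the methyl ketone and of the acetal on the vinylogous acid, while the silyl ethers flanking the prenyl group stay on and block chroman formation.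

Step 13
Reactants: 28 3-{[5-acetyl-6-hydroxy-3-(3-methylbut-2-enyl)-2,4-bis(triisopropylsilyloxy)phenyl]methyl}-6-ethyl-4-hydroxy-5-methylpyran-2-one
Product: 29 arzanol
Conditions: Bu4NF (3 equiv), AcOH (3 equiv), THF, 0 °C → rt
Reagents that add atoms: none
Why: Fluoride cleavage of the two aryl silyl ethers, buffered with acetic acid so that the acidic acylphloroglucinol and hydroxypyranone are not left as free anions, should release the target.

**Compound list**

1 | diethyl 2-(prop-2-ynyl)malonate | CCOC(=O)C(CC#C)C(=O)OCC | starting material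
2 | 2-(prop-2-ynyl)malonic acid | OC(=O)C(CC#C)C(=O)O | intermediate
3 | 2-(prop-2-ynyl)malonyl dichloride | ClC(=O)C(CC#C)C(=O)Cl | intermediate
4 | pentan-3-one | CCC(=O)CC | starting material
5 | trimethyl(pent-2-en-3-yloxy)silane (E/Z mixture) | CC=C(CC)O[Si](C)(C)C | intermediate
6 | 6-ethyl-4-hydroxy-5-methyl-3-(prop-2-ynyl)pyran-2-one | CCc1oc(=O)c(CC#C)c(O)c1C | intermediate
7 | 6-ethyl-4-(methoxymethoxy)-5-methyl-3-(prop-2-ynyl)pyran-2-one | CCc1oc(=O)c(CC#C)c(OCOC)c1C | intermediate
8 | lithium acetylide of 7 | CCc1oc(=O)c(CC#C[Li])c(OCOC)c1C | intermediate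
9 | lithium ynolate from 8 | CCc1oc(=O)c(CC#CO[Li])c(OCOC)c1C | intermediate
10 | 6-ethyl-4-(methoxymethoxy)-5-methyl-3-[3-(triisopropylsilyloxy)prop-2-ynyl]pyran-2-one | CCc1oc(=O)c(CC#CO[Si](C(C)C)(C(C)C)C(C)C)c(OCOC)c1C | intermediate
11 | 1-bromo-3-methylbut-2-ene (prenyl bromide) | CC(C)=CCBr | starting material
12 | ethynylmagnesium bromide | C#C[Mg]Br | starting material
13 | 5-methylhex-4-en-1-yne | C#CCC=C(C)C | intermediate
14 | lithium acetylide of 13 | [Li]C#CCC=C(C)C | intermediate
15 | lithium 5-methylhex-4-en-1-yn-1-olate | [Li]OC#CCC=C(C)C | intermediate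
16 | triisopropyl[(5-methylhex-4-en-1-ynyl)oxy]silane | CC(C)=CCC#CO[Si](C(C)C)(C(C)C)C(C)C | intermediate
17 | acetone | CC(C)=O | starting material
18 | ketene | C=C=O | intermediate
19 | 2-(3-methylbut-2-enyl)-3-(triisopropylsilyloxy)cyclobut-2-en-1-one | O=C1CC(O[Si](C(C)C)(C(C)C)C(C)C)=C1CC=C(C)C | intermediate
20 | 2-(3-methylbut-2-enyl)-3-(triisopropylsilyloxy)buta-1,3-dien-1-one | O=C=C(CC=C(C)C)C(=C)O[Si](C(C)C)(C(C)C)C(C)C | intermediate
21 | 2-{[6-ethyl-4-(methoxymethoxy)-5-methyl-2-oxopyran-3-yl]methyl}-4-(3-methylbut-2-enyl)-3-(triisopropylsilyloxy)-4-[1-(triisopropylsilyloxy)vinyl]cyclobut-2-en-1-one (racemic) | O=C1C(Cc2c(OCOC)c(C)c(CC)oc2=O)=C(O[Si](C(C)C)(C(C)C)C(C)C)C1(CC=C(C)C)C(=C)O[Si](C(C)C)(C(C)C)C(C)C | intermediate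
22 | 2-{[6-ethyl-4-(methoxymethoxy)-5-methyl-2-oxopyran-3-yl]methyl}-4-(3-methylbut-2-enyl)-3,5-bis(triisopropylsilyloxy)hexa-1,3,5-trien-1-one (ketene-bearing carbon and vinyl group cis on the central alkene) | O=C=C(Cc1c(OCOC)c(C)c(CC)oc1=O)/C(O[Si](C(C)C)(C(C)C)C(C)C)=C(CC=C(C)C)\C(=C)O[Si](C(C)C)(C(C)C)C(C)C | intermediate
23 | 2-{[6-ethyl-4-(methoxymethoxy)-5-methyl-2-oxopyran-3-yl]methyl}-4-(3-methylbut-2-enyl)-3,5-bis(triisopropylsilyloxy)cyclohexa-2,4-dien-1-one | O=C1CC(O[Si](C(C)C)(C(C)C)C(C)C)=C(CC=C(C)C)C(O[Si](C(C)C)(C(C)C)C(C)C)=C1Cc1c(OCOC)c(C)c(CC)oc1=O | intermediate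
24 | 6-ethyl-3-{[6-hydroxy-3-(3-methylbut-2-enyl)-2,4-bis(triisopropylsilyloxy)phenyl]methyl}-4-(methoxymethoxy)-5-methylpyran-2-one | CCc1oc(=O)c(Cc2c(O)cc(O[Si](C(C)C)(C(C)C)C(C)C)c(CC=C(C)C)c2O[Si](C(C)C)(C(C)C)C(C)C)c(OCOC)c1C | intermediate
25 | 6-ethyl-3-{[6-hydroxy-5-iodo-3-(3-methylbut-2-enyl)-2,4-bis(triisopropylsilyloxy)phenyl]methyl}-4-(methoxymethoxy)-5-methylpyran-2-one | CCc1oc(=O)c(Cc2c(O)c(I)c(O[Si](C(C)C)(C(C)C)C(C)C)c(CC=C(C)C)c2O[Si](C(C)C)(C(C)C)C(C)C)c(OCOC)c1C | intermediate
26 | tributyl(1-ethoxyvinyl)stannane | CCCC[Sn](CCCC)(CCCC)C(=C)OCC | starting material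
27 | 3-{[5-(1-ethoxyvinyl)-6-hydroxy-3-(3-methylbut-2-enyl)-2,4-bis(triisopropylsilyloxy)phenyl]methyl}-6-ethyl-4-(methoxymethoxy)-5-methylpyran-2-one | CCc1oc(=O)c(Cc2c(O)c(C(=C)OCC)c(O[Si](C(C)C)(C(C)C)C(C)C)c(CC=C(C)C)c2O[Si](C(C)C)(C(C)C)C(C)C)c(OCOC)c1C | intermediate
28 | 3-{[5-acetyl-6-hydroxy-3-(3-methylbut-2-enyl)-2,4-bis(triisopropylsilyloxy)phenyl]methyl}-6-ethyl-4-hydroxy-5-methylpyran-2-one | CCc1oc(=O)c(Cc2c(O)c(C(C)=O)c(O[Si](C(C)C)(C(C)C)C(C)C)c(CC=C(C)C)c2O[Si](C(C)C)(C(C)C)C(C)C)c(O)c1C | intermediate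
29 | arzanol, 3-{[3-acetyl-2,4,6-trihydroxy-5-(3-methylbut-2-enyl)phenyl]methyl}-6-ethyl-4-hydroxy-5-methylpyran-2-one | CCc1oc(=O)c(Cc2c(O)c(CC=C(C)C)c(O)c(C(C)=O)c2O)c(O)c1C | target

**Count and risks**

Total steps: 13. Longest linear sequence: 9 steps (1, 2, 4, 5, 6, 10, 11, 12, 13); step 3 and steps 7–9 are side branches.

Steps most likely to fail:

1. Step 10. The 3-siloxycyclobutenone is a vinylogous silyl ester and may open to the vinylketene only slowly. At the temperature then required, silyl migration or propargyl–allene isomerisation of the siloxyalkyne, or ketene dimerisation, could outrun the cycloaddition. Fallback (sets out from 5 and 11, returns at 29): ring B is taken from a preformed phloroglucinol and joined to ring A by a Mannich-type methylene transfer. Silyl enol ether 5 is condensed with malonyl dichloride as in step 4 to give 6-ethyl-4-hydroxy-5-methylpyran-2-one F1. Commercial 2,4,6-trihydroxyacetophenone is C-prenylated with 11 in cold aqueous KOH to give 1-[2,4,6-trihydroxy-3-(3-methylbut-2-enyl)phenyl]ethanone F2. F1 is treated with dimethylmethyleneammonium iodide to give 3-[(dimethylamino)methyl]-6-ethyl-4-hydroxy-5-methylpyran-2-one F3. On warming with F2, F3 loses dimethylamine to 6-ethyl-5-methyl-3-methylidenepyran-2,4-dione F4, which is trapped at the one free ring carbon of F2 to give arzanol 29.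

2. Step 6. Proton transfer from the C6 ethyl group of ring A to the acetylide or the amide base, and attack of peroxide or alkoxide on the lactone, may compete with oxygen transfer so that the ynolate does not form cleanly. Fallback (sets out from 6, returns at 10): the unprotected pyranone is used, so that its own anion shields ring A. Two equivalents of LiN(SiMe3)2 convert 6 into dilithium acetylide–pyronate F5, which is no longer acidic at the ethyl group and is a poor electrophile. Lithium tert-butyl peroxide oxidises it to dilithium ynolate–pyronate F6. One equivalent of i-Pr3SiOTf at −78 °C silylates the far more basic ynolate oxygen to give lithium 6-ethyl-5-methyl-2-oxo-3-[3-(triisopropylsilyloxy)prop-2-ynyl]pyran-4-olate F7. Chloromethyl methyl ether then caps the pyronate in the same flask and gives 10 without passing through 7.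

3. Step 12. Oxidative addition and transmetalation at the electron-rich C5' iodide, which is flanked by a hydroxyl and a bulky siloxy group, may be slow enough that protodeiodination takes over. Fallback (sets out from 24, returns at 28): the acetyl group is delivered from oxygen. Phenol 24 is acetylated (Ac2O, pyridine) to 2-{[6-ethyl-4-(methoxymethoxy)-5-methyl-2-oxopyran-3-yl]methyl}-4-(3-methylbut-2-enyl)-3,5-bis(triisopropylsilyloxy)phenyl acetate F8. A Fries rearrangement with TiCl4 in CH2Cl2 (−40 → 0 °C) moves the acyl group to the only free ortho carbon, giving 3-{[5-acetyl-6-hydroxy-3-(3-methylbut-2-enyl)-2,4-bis(triisopropylsilyloxy)phenyl]methyl}-6-ethyl-4-(methoxymethoxy)-5-methylpyran-2-one F9. The dilute HCl treatment of step 12 then removes any methoxymethyl ether that survives and gives 28.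

**Further compounds**

F1 | step 10 | 6-ethyl-4-hydroxy-5-methylpyran-2-one | CCc1oc(=O)cc(O)c1C
F2 | step 10 | 1-[2,4,6-trihydroxy-3-(3-methylbut-2-enyl)phenyl]ethanone | CC(=O)c1c(O)cc(O)c(CC=C(C)C)c1O
F3 | step 10 | 3-[(dimethylamino)methyl]-6-ethyl-4-hydroxy-5-methylpyran-2-one | CCc1oc(=O)c(CN(C)C)c(O)c1C
F4 | step 10 | 6-ethyl-5-methyl-3-methylidenepyran-2,4-dione | CCC1=C(C)C(=O)C(=C)C(=O)O1
F5 | step 6 | dilithium acetylide–pyronate of 6 | [Li+].[Li+].CCc1oc(=O)c(CC#[C-])c([O-])c1C
F6 | step 6 | dilithium ynolate–pyronate from F5 | [Li+].[Li+].CCc1oc(=O)c(CC#C[O-])c([O-])c1C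
F7 | step 6 | lithium 6-ethyl-5-methyl-2-oxo-3-[3-(triisopropylsilyloxy)prop-2-ynyl]pyran-4-olate | [Li+].CCc1oc(=O)c(CC#CO[Si](C(C)C)(C(C)C)C(C)C)c([O-])c1C
F8 | step 12 | 2-{[6-ethyl-4-(methoxymethoxy)-5-methyl-2-oxopyran-3-yl]methyl}-4-(3-methylbut-2-enyl)-3,5-bis(triisopropylsilyloxy)phenyl acetate | CCc1oc(=O)c(Cc2c(OC(C)=O)cc(O[Si](C(C)C)(C(C)C)C(C)C)c(CC=C(C)C)c2O[Si](C(C)C)(C(C)C)C(C)C)c(OCOC)c1C
F9 | step 12 | 3-{[5-acetyl-6-hydroxy-3-(3-methylbut-2-enyl)-2,4-bis(triisopropylsilyloxy)phenyl]methyl}-6-ethyl-4-(methoxymethoxy)-5-methylpyran-2-one | CCc1oc(=O)c(Cc2c(O)c(C(C)=O)c(O[Si](C(C)C)(C(C)C)C(C)C)c(CC=C(C)C)c2O[Si](C(C)C)(C(C)C)C(C)C)c(OCOC)c1C
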